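**Retrosynthetic overview**
1. The last step is one acidolysis of all protecting groups; before it, both caffeoyl esters are put on together (O3 of ring B, O5 of ring A).
2. Ring A is cut at C6–C1 and C3–C4 into a silyloxyacetone enol ether (C4–C5–C6) and the 4-alkoxy-2-oxobut-3-enoyl ester of the ring B tertiary alcohol (C7, C1–C2–C3); a Cu(OTf)2/bis(oxazoline) hetero-Diels–Alder/aldol cascade joins them.
3. Enabling feature: in ring A, C1 carries O1 and the ester carbon C7 (latent 1,2-dicarbonyl), O3 sits β to C1 (latent oxadiene O=C1–C2=C3–O3), and C5–O is flanked by C4–O and the C6 methylene (latent α-oxygenated methyl ketone). The hindered tertiary ester O1(ring B)–C7 is therefore made by simple acylation before C1 becomes quaternary.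
4. Ring B, which has the same configuration, is made first by the same annulation on a tert-butyl ester; C5 of each ring is set by hydroxyl-directed reduction.
5. Ring order: transient dihydropyran, then cyclohexane B (step 3); transient dihydropyran, then cyclohexane A (step 7); the arenes arrive with the caffeoyl units (step 12).

Key step: step 7

Remark: both cyclohexane units of the target are antipodal to natural (−)-quinic acid, so neither is taken from the chiral pool.
Remark: rings are numbered as in quinic acid (C1 carboxyl-bearing, O3 cis to O4, O5 trans to O4); ring B carries the free carboxyl in the target, ring A acylates O1 of ring B; TBS = tert-butyldimethylsilyl, TMS = trimethylsilyl, (S,S)-t-Bu-box = 2,2'-(propane-2,2-diyl)bis[(4S)-4-tert-butyl-4,5-dihydro-1,3-oxazole].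
Assumption: the Cu(OTf)2 complex of the (S,S)-ligand is taken to leave open the Re face of C3 of the chelated keto ester, by analogy with its additions to chelated 2-oxo esters; should the sense be opposite, the (R,R)-ligand is used in steps 3 and 7.

**Step 1**
Reactants: 1 benzyl vinyl ether; 2 oxalyl chloride; 3 tert-butanol
Product: 5 tert-butyl (E)-4-(benzyloxy)-2-oxobut-3-enoate, via keto acyl chloride 4 (not isolated)
Conditions: 2 (1.5 equiv), CH2Cl2, 0 °C → rt; evaporate; then 3, pyridine, CH2Cl2, 0 °C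
Reagents that add atoms: none
Why: Oxalyl chloride acylates the nucleophilic β-carbon of the enol ether and loss of HCl should give the conjugated (E)-4-alkoxy-2-oxobut-3-enoyl chloride (known acylation of vinyl ethers with oxalyl chloride), which then esterifies tert-butanol.

**Step 2**
Reactants: 6 1-(TBSO)propan-2-one
Product: 7 (Z)-1-(TBSO)-2-(TMSO)prop-1-ene
Conditions: TMSOTf (1.1 equiv), Et3N (1.3 equiv), Et2O, 0 °C → rt; fractional distillation
Reagents that add atoms: trimethylsilyl trifluoromethanesulfonate, C[Si](C)(C)OS(=O)(=O)C(F)(F)F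
Why: Equilibrating soft enolisation (silyl enol ether formation with silyl triflate and amine) should favour the more substituted enol ether with the two silyloxy groups cis, and the terminal regioisomer is removed by distillation.

**Step 3**
Reactants: 5 tert-butyl (E)-4-(benzyloxy)-2-oxobut-3-enoate; 7 (Z)-1-(TBSO)-2-(TMSO)prop-1-ene
Product: 10 tert-butyl (1R,3S,4S)-3-(benzyloxy)-4-(TBSO)-1-hydroxy-5-oxocyclohexane-1-carboxylate, via dihydropyran silyl ketal 8 (not isolated), via diketo ester 9 (not isolated)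
Conditions: Cu(OTf)2 (10 mol %), (S,S)-t-Bu-box (11 mol %), 7 (1.5 equiv), CH2Cl2, −78 → −20 °C; then H2O (3 equiv), THF, −20 °C → rt
Reagents that add atoms: none
Why: Proposed new method: the copper-chelated 1-oxadiene of 5 should add enol ether 7 endo on the Re face of C3 (known bis(oxazoline)–Cu(OTf)2 inverse-demand hetero-Diels–Alder reaction of 4-alkoxy-2-oxobut-3-enoates, which sets C3 and, through the (Z)-geometry of 7, C4), and hydrolysis of the silyl ketal then lets the methyl-ketone enol attack the still copper-bound keto ester in a 6-(enolendo)-exo-trig aldol (closest known: ring-closing aldol of 2,6-dioxoheptanoates to dehydroquinates), the chair with equatorial ester and axial O3 placing the new C1 hydroxyl cis to O3 and O4.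

**Step 4**
Reactants: 10 tert-butyl (1R,3S,4S)-3-(benzyloxy)-4-(TBSO)-1-hydroxy-5-oxocyclohexane-1-carboxylate
Product: 11 tert-butyl (1S,3S,4R,5S)-3-(benzyloxy)-4-(TBSO)-1,5-dihydroxycyclohexane-1-carboxylate
Conditions: Me4NBH(OAc)3 (5 equiv), MeCN/AcOH (1:1), −30 → −20 °C
Reagents that add atoms: none
Why: Exchange of the tertiary C1 hydroxyl onto boron and intramolecular hydride delivery to the same face of the C5 ketone (Evans–Saksena hydroxyl-directed reduction) should give the 1,5-anti diol, so the new C5 hydroxyl is trans to O4 and cis to the ester carbon.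

**Step 5**
Reactants: 11 tert-butyl (1S,3S,4R,5S)-3-(benzyloxy)-4-(TBSO)-1,5-dihydroxycyclohexane-1-carboxylate
Product: 12 tert-butyl (1R,3S,4S,5S)-3-(benzyloxy)-4,5-bis(TBSO)-1-hydroxycyclohexane-1-carboxylate
Conditions: TBSOTf (1.1 equiv), 2,6-lutidine, CH2Cl2, −78 °C
Reagents that add atoms: tert-butyldimethylsilyl trifluoromethanesulfonate, CC(C)(C)[Si](C)(C)OS(=O)(=O)C(F)(F)F
Why: At low temperature the secondary equatorial C5 hydroxyl should be silylated much faster than the tertiary α-hydroxy ester hydroxyl (silyl ether formation), which leaves only O1 free for step 6.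

**Step 6**
Reactants: 12 tert-butyl (1R,3S,4S,5S)-3-(benzyloxy)-4,5-bis(TBSO)-1-hydroxycyclohexane-1-carboxylate; 13 tert-butyl vinyl ether; 2 oxalyl chloride
Product: 15 tert-butyl (1R,3S,4S,5S)-3-(benzyloxy)-4,5-bis(TBSO)-1-{[(E)-4-tert-butoxy-2-oxobut-3-enoyl]oxy}cyclohexane-1-carboxylate, via keto acyl chloride 14 (not isolated)
Conditions: 13, 2 (1.5 equiv), pyridine (1.0 equiv), CH2Cl2, −20 → 0 °C; evaporate; then 12, pyridine, DMAP (0.2 equiv), CH2Cl2, 0 °C → rt
Reagents that add atoms: none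
Why: The planar, highly electrophilic α-keto acyl chloride should acylate the tertiary hydroxyl as oxalyl chlorides do in the preparation of tert-alkyl oxalates (acylation of an alcohol), so the hindered inter-ring ester is in place before C1 of ring A is quaternary.

**Step 7**
Reactants: 15 tert-butyl (1R,3S,4S,5S)-3-(benzyloxy)-4,5-bis(TBSO)-1-{[(E)-4-tert-butoxy-2-oxobut-3-enoyl]oxy}cyclohexane-1-carboxylate; 7 (Z)-1-(TBSO)-2-(TMSO)prop-1-ene
Product: 18 tert-butyl (1R,3S,4S,5S)-3-(benzyloxy)-4,5-bis(TBSO)-1-{[(1R,3S,4S)-3-tert-butoxy-4-(TBSO)-1-hydroxy-5-oxocyclohexane-1-carbonyl]oxy}cyclohexane-1-carboxylate, via ring A dihydropyran silyl ketal 16 (not isolated), via ring A diketo ester 17 (not isolated)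
Conditions: Cu(OTf)2 (10 mol %), (S,S)-t-Bu-box (11 mol %), 7 (1.5 equiv), CH2Cl2, −78 → −20 °C; then H2O (3 equiv), THF, −20 °C → rt
Reagents that add atoms: none
Why: Proposed new method: the 1,2-dicarbonyl unit of 15 chelates the divalent copper bis(oxazoline) complex and the resulting 1-oxadiene adds the electron-rich enol ether 7 in an endo inverse-demand hetero-Diels–Alder reaction ([4+2] closure of a transient dihydropyran, C3–C4 formed; closest known reaction: bis(oxazoline)–Cu(OTf)2-catalysed hetero-Diels–Alder reactions of 4-alkoxy-2-oxobut-3-enoates with enol ethers), after which water cleaves the anomeric silyl ketal of 16 to diketo ester 17, whose keto ester stays copper-bound and is attacked by the methyl-ketone enol in a 6-(enolendo)-exo-trig aldol that forms C6–C1 and closes the cyclohexane (closest known: ring-closing aldol of 2,6-dioxoheptanoates to dehydroquinates and Lewis-acid-promoted additions to copper-bound pyruvates). C3 is set by the ligand, whose tert-butyl groups in the square-planar chelate should leave the Re face of C3 open. C4 follows from the (Z)-geometry of 7 and the endo position of its trimethylsilyloxy group, which put O4 cis to O3. C1 is set in a chair transition state with the ester equatorial, the C4 silyloxy group in the enol plane and the axial C3 ether oxygen syn to the copper-bound carbonyl oxygen, so the new hydroxyl should come out cis to O3 and O4. The step needs attack of C4 and not C6 on C3, and no β-elimination of tert-butanol: the first is fixed by the internal enol ether 7, the second by the non-basic medium and by C1/C2 staying an enol ether until ring opening.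

**Step 8**
Reactants: 18 tert-butyl (1R,3S,4S,5S)-3-(benzyloxy)-4,5-bis(TBSO)-1-{[(1R,3S,4S)-3-tert-butoxy-4-(TBSO)-1-hydroxy-5-oxocyclohexane-1-carbonyl]oxy}cyclohexane-1-carboxylate
Product: 19 tert-butyl (1R,3S,4S,5S)-3-(benzyloxy)-4,5-bis(TBSO)-1-{[(1S,3S,4R,5S)-3-tert-butoxy-4-(TBSO)-1,5-dihydroxycyclohexane-1-carbonyl]oxy}cyclohexane-1-carboxylate
Conditions: Me4NBH(OAc)3 (5 equiv), MeCN/AcOH (1:1), −30 → −20 °C
Reagents that add atoms: none
Why: As in step 4, the ring A tertiary hydroxyl should deliver hydride to its own face of the C5 ketone (Evans–Saksena hydroxyl-directed reduction), giving the C5 hydroxyl trans to O1 and O4.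

**Step 9**
Reactants: 19 tert-butyl (1R,3S,4S,5S)-3-(benzyloxy)-4,5-bis(TBSO)-1-{[(1S,3S,4R,5S)-3-tert-butoxy-4-(TBSO)-1,5-dihydroxycyclohexane-1-carbonyl]oxy}cyclohexane-1-carboxylate
Product: 20 tert-butyl (1R,3S,4S,5S)-4,5-bis(TBSO)-3-hydroxy-1-{[(1S,3S,4R,5S)-3-tert-butoxy-4-(TBSO)-1,5-dihydroxycyclohexane-1-carbonyl]oxy}cyclohexane-1-carboxylate
Conditions: H2 (1 atm), Pd/C (10 wt %), EtOAc, rt
Reagents that add atoms: none
Why: Hydrogenolysis of the benzyl ether should free O3 of ring B while silyl ethers, tert-butyl groups and esters stay untouched.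

**Step 10**
Reactants: 21 3,4-dihydroxybenzaldehyde; 22 2,2-dimethoxypropane
Product: 23 2,2-dimethyl-1,3-benzodioxole-5-carbaldehyde
Conditions: TsOH·H2O (5 mol %), toluene, reflux, 4 Å molecular sieves (removal of MeOH)
Reagents that add atoms: none
Why: Acid-catalysed transketalisation of the catechol (cyclic ketal formation) is driven by removal of methanol.

**Step 11**
Reactants: 23 2,2-dimethyl-1,3-benzodioxole-5-carbaldehyde; 24 malonic acid
Product: 25 (E)-3-(2,2-dimethyl-1,3-benzodioxol-5-yl)prop-2-enoic acid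
Conditions: pyridine, piperidine (cat.), 90 °C
Reagents that add atoms: none
Why: Knoevenagel condensation with decarboxylation in situ (Doebner modification) should give the (E)-cinnamic acid.

**Step 12**
Reactants: 20 tert-butyl (1R,3S,4S,5S)-4,5-bis(TBSO)-3-hydroxy-1-{[(1S,3S,4R,5S)-3-tert-butoxy-4-(TBSO)-1,5-dihydroxycyclohexane-1-carbonyl]oxy}cyclohexane-1-carboxylate; 25 (E)-3-(2,2-dimethyl-1,3-benzodioxol-5-yl)prop-2-enoic acid
Product: 27 tert-butyl (1R,3S,4S,5S)-4,5-bis(TBSO)-3-{[(E)-3-(2,2-dimethyl-1,3-benzodioxol-5-yl)prop-2-enoyl]oxy}-1-{[(1R,3S,4S,5S)-3-tert-butoxy-4-(TBSO)-5-{[(E)-3-(2,2-dimethyl-1,3-benzodioxol-5-yl)prop-2-enoyl]oxy}-1-hydroxycyclohexane-1-carbonyl]oxy}cyclohexane-1-carboxylate, via cinnamoyl chloride 26 (not isolated)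
Conditions: 25 (3 equiv), (COCl)2, DMF (cat.), CH2Cl2, 0 °C → rt; evaporate; then 20, pyridine, DMAP, CH2Cl2, rt
Reagents that add atoms: none
Why: DMAP-catalysed acylation should esterify the two free secondary hydroxyls (O3 of ring B, O5 of ring A), while the tertiary ring A hydroxyl next to the ester is too hindered to react.

**Step 13**
Reactants: 27 the fully protected bis-ester named in step 12
Product: 28 target: 3-O-caffeoyl-1-O-(5-O-caffeoylquinoyl)quinic acid with both quinic units antipodal to the natural acid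
Conditions: CF3CO2H/H2O (9:1), 0 °C → rt
Reagents that add atoms: none
Why: Acidolysis (global deprotection) should remove the tert-butyl ester and ether, the three silyl ethers and both catechol ketals in one operation, while the carboxylic esters survive, including the tertiary inter-ring ester whose cleavage would need a cation next to a carboxyl group.

**Compound list**
1 | benzyl vinyl ether | C=COCc1ccccc1 | starting material
2 | oxalyl chloride | O=C(Cl)C(=O)Cl | starting material
3 | tert-butanol | CC(C)(C)O | starting material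
4 | (E)-4-(benzyloxy)-2-oxobut-3-enoyl chloride | O=C(Cl)C(=O)/C=C/OCc1ccccc1 | intermediate
5 | tert-butyl (E)-4-(benzyloxy)-2-oxobut-3-enoate | CC(C)(C)OC(=O)C(=O)/C=C/OCc1ccccc1 | intermediate
6 | 1-(tert-butyldimethylsilyloxy)propan-2-one | CC(=O)CO[Si](C)(C)C(C)(C)C | starting material
7 | (Z)-1-(tert-butyldimethylsilyloxy)-2-(trimethylsilyloxy)prop-1-ene | C/C(O[Si](C)(C)C)=C/O[Si](C)(C)C(C)(C)C | intermediate
8 | tert-butyl (2S,3S,4S)-4-(benzyloxy)-3-(TBSO)-2-methyl-2-(TMSO)-3,4-dihydro-2H-pyran-6-carboxylate | CC(C)(C)OC(=O)C1=C[C@H](OCc2ccccc2)[C@H](O[Si](C)(C)C(C)(C)C)[C@](C)(O[Si](C)(C)C)O1 | intermediate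
9 | tert-butyl (4S,5S)-4-(benzyloxy)-5-(TBSO)-2,6-dioxoheptanoate | CC(C)(C)OC(=O)C(=O)C[C@H](OCc1ccccc1)[C@H](O[Si](C)(C)C(C)(C)C)C(C)=O | intermediate
10 | tert-butyl (1R,3S,4S)-3-(benzyloxy)-4-(TBSO)-1-hydroxy-5-oxocyclohexane-1-carboxylate | CC(C)(C)OC(=O)[C@@]1(O)C[C@H](OCc2ccccc2)[C@H](O[Si](C)(C)C(C)(C)C)C(=O)C1 | intermediate
11 | tert-butyl (1S,3S,4R,5S)-3-(benzyloxy)-4-(TBSO)-1,5-dihydroxycyclohexane-1-carboxylate | CC(C)(C)OC(=O)[C@@]1(O)C[C@H](OCc2ccccc2)[C@H](O[Si](C)(C)C(C)(C)C)[C@@H](O)C1 | intermediate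
12 | tert-butyl (1R,3S,4S,5S)-3-(benzyloxy)-4,5-bis(TBSO)-1-hydroxycyclohexane-1-carboxylate | CC(C)(C)OC(=O)[C@@]1(O)C[C@H](OCc2ccccc2)[C@H](O[Si](C)(C)C(C)(C)C)[C@@H](O[Si](C)(C)C(C)(C)C)C1 | intermediate
13 | tert-butyl vinyl ether | C=COC(C)(C)C | starting material
14 | (E)-4-tert-butoxy-2-oxobut-3-enoyl chloride | O=C(Cl)C(=O)/C=C/OC(C)(C)C | intermediate
15 | tert-butyl (1R,3S,4S,5S)-3-(benzyloxy)-4,5-bis(TBSO)-1-{[(E)-4-tert-butoxy-2-oxobut-3-enoyl]oxy}cyclohexane-1-carboxylate | CC(C)(C)OC(=O)[C@@]1(OC(=O)C(=O)/C=C/OC(C)(C)C)C[C@H](OCc2ccccc2)[C@H](O[Si](C)(C)C(C)(C)C)[C@@H](O[Si](C)(C)C(C)(C)C)C1 | intermediate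
16 | ring B ester (ring B as in 15) of (2S,3S,4S)-4-tert-butoxy-3-(TBSO)-2-methyl-2-(TMSO)-3,4-dihydro-2H-pyran-6-carboxylic acid | CC(C)(C)OC(=O)[C@@]1(OC(=O)C2=C[C@H](OC(C)(C)C)[C@H](O[Si](C)(C)C(C)(C)C)[C@](C)(O[Si](C)(C)C)O2)C[C@H](OCc2ccccc2)[C@H](O[Si](C)(C)C(C)(C)C)[C@@H](O[Si](C)(C)C(C)(C)C)C1 | intermediate
17 | ring B ester (ring B as in 15) of (4S,5S)-4-tert-butoxy-5-(TBSO)-2,6-dioxoheptanoic acid | CC(C)(C)OC(=O)[C@@]1(OC(=O)C(=O)C[C@H](OC(C)(C)C)[C@H](O[Si](C)(C)C(C)(C)C)C(C)=O)C[C@H](OCc2ccccc2)[C@H](O[Si](C)(C)C(C)(C)C)[C@@H](O[Si](C)(C)C(C)(C)C)C1 | intermediate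
18 | tert-butyl (1R,3S,4S,5S)-3-(benzyloxy)-4,5-bis(TBSO)-1-{[(1R,3S,4S)-3-tert-butoxy-4-(TBSO)-1-hydroxy-5-oxocyclohexane-1-carbonyl]oxy}cyclohexane-1-carboxylate | CC(C)(C)OC(=O)[C@@]1(OC(=O)[C@@]2(O)C[C@H](OC(C)(C)C)[C@H](O[Si](C)(C)C(C)(C)C)C(=O)C2)C[C@H](OCc2ccccc2)[C@H](O[Si](C)(C)C(C)(C)C)[C@@H](O[Si](C)(C)C(C)(C)C)C1 | intermediate
19 | tert-butyl (1R,3S,4S,5S)-3-(benzyloxy)-4,5-bis(TBSO)-1-{[(1S,3S,4R,5S)-3-tert-butoxy-4-(TBSO)-1,5-dihydroxycyclohexane-1-carbonyl]oxy}cyclohexane-1-carboxylate | CC(C)(C)OC(=O)[C@@]1(OC(=O)[C@@]2(O)C[C@H](OC(C)(C)C)[C@H](O[Si](C)(C)C(C)(C)C)[C@@H](O)C2)C[C@H](OCc2ccccc2)[C@H](O[Si](C)(C)C(C)(C)C)[C@@H](O[Si](C)(C)C(C)(C)C)C1 | intermediate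
20 | tert-butyl (1R,3S,4S,5S)-4,5-bis(TBSO)-3-hydroxy-1-{[(1S,3S,4R,5S)-3-tert-butoxy-4-(TBSO)-1,5-dihydroxycyclohexane-1-carbonyl]oxy}cyclohexane-1-carboxylate | CC(C)(C)OC(=O)[C@@]1(OC(=O)[C@@]2(O)C[C@H](OC(C)(C)C)[C@H](O[Si](C)(C)C(C)(C)C)[C@@H](O)C2)C[C@H](O)[C@H](O[Si](C)(C)C(C)(C)C)[C@@H](O[Si](C)(C)C(C)(C)C)C1 | intermediate
21 | 3,4-dihydroxybenzaldehyde | O=Cc1ccc(O)c(O)c1 | starting material
22 | 2,2-dimethoxypropane | COC(C)(C)OC | starting material
23 | 2,2-dimethyl-1,3-benzodioxole-5-carbaldehyde | O=Cc1ccc2OC(C)(C)Oc2c1 | intermediate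
24 | malonic acid | OC(=O)CC(=O)O | starting material
25 | (E)-3-(2,2-dimethyl-1,3-benzodioxol-5-yl)prop-2-enoic acid | OC(=O)/C=C/c1ccc2OC(C)(C)Oc2c1 | intermediate
26 | (E)-3-(2,2-dimethyl-1,3-benzodioxol-5-yl)prop-2-enoyl chloride | O=C(Cl)/C=C/c1ccc2OC(C)(C)Oc2c1 | intermediate
27 | tert-butyl (1R,3S,4S,5S)-4,5-bis(TBSO)-3-{[(E)-3-(2,2-dimethyl-1,3-benzodioxol-5-yl)prop-2-enoyl]oxy}-1-{[(1R,3S,4S,5S)-3-tert-butoxy-4-(TBSO)-5-{[(E)-3-(2,2-dimethyl-1,3-benzodioxol-5-yl)prop-2-enoyl]oxy}-1-hydroxycyclohexane-1-carbonyl]oxy}cyclohexane-1-carboxylate | CC(C)(C)OC(=O)[C@@]1(OC(=O)[C@@]2(O)C[C@H](OC(C)(C)C)[C@H](O[Si](C)(C)C(C)(C)C)[C@@H](OC(=O)/C=C/c3ccc4OC(C)(C)Oc4c3)C2)C[C@H](OC(=O)/C=C/c2ccc3OC(C)(C)Oc3c2)[C@H](O[Si](C)(C)C(C)(C)C)[C@@H](O[Si](C)(C)C(C)(C)C)C1 | intermediate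
28 | target: 3-O-caffeoyl-1-O-(5-O-caffeoylquinoyl)quinic acid, both quinic units antipodal to the natural acid; ring B (1S,3S,4R,5S) with the caffeoyloxy group on C3, ring A (1R,3S,4S,5S) with the caffeoyloxy group on C5 | O=C(/C=C/c1ccc(O)c(O)c1)O[C@H]1C[C@@](O)(C(=O)O[C@]2(C(=O)O)C[C@H](OC(=O)/C=C/c3ccc(O)c(O)c3)[C@H](O)[C@@H](O)C2)C[C@H](O)[C@@H]1O | target

**Step count and risks**
Total step count: 13. Longest linear sequence: 10 steps (1, 3, 4, 5, 6, 7, 8, 9, 12, 13).

Steps most likely to fail: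

1. Step 7 (proposed new method). The cascade may stop after the cycloaddition because enolisation of the methyl ketone is slow. The diketo ester may lose tert-butanol by β-elimination through its C1/C2 enol before the ring closes. The Lewis acid may cleave the vinylogous tert-butyl ester. Facial control at C1 in the aldol may be poor. Fallback with known reactions: setting out from 15, the hetero-Diels–Alder reaction with 7 is run alone under the same Cu(OTf)2/(S,S)-t-Bu-box catalysis and quenched with methanol and pyridinium p-toluenesulfonate. This exchanges the labile silyl ketal for the chromatography-stable ring A dihydropyran methyl ketal F1. F1 is opened with aqueous acetic acid in THF to diketo ester 17. Then 17 is closed in a separate step by an enamine-mediated aldol (pyrrolidine, AcOH, CH2Cl2, 0 °C), a known ring closure of 1,5-dicarbonyl compounds onto 2-oxo esters, which comes back to the route at 18. C1 epimers, if formed, are separated at this stage.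

2. Step 3 (proposed new method). The same processes can fail on the simple ester. In addition, enantioselectivity may erode if the trisubstituted enol ether adds stepwise, and carry-over of the E-isomer of 7 would lower the cis relation of O3 and O4. Fallback with known reactions: setting out from 5 and 7, the cycloaddition alone is run under the same catalyst and quenched with methanol and pyridinium p-toluenesulfonate to give the dihydropyran methyl ketal F2. Aqueous acetic acid opens F2 to diketo ester 9. Then 9 is cyclised in a separate step by enamine catalysis with L-proline (DMSO, rt), a known ring-closing aldol, which returns to the route at 10.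

3. Step 6. Pyridine or DMAP may attack the β-alkoxyvinyl carbon of acyl chloride 14 with loss of tert-butanol and oligomerisation, or HCl may cleave the tert-butyl enol ether, so that too little acyl chloride reaches the slowly reacting tertiary hydroxyl. Fallback that reverses the order of the two acylations: setting out from 12, oxalyl chloride alone (excess, pyridine, CH2Cl2, 0 °C) converts the tertiary hydroxyl into the ring B chlorooxalate F3, as is known for tertiary alcohols, and the excess reagent is evaporated. F3, now an ordinary alkyl chlorooxoacetate, then acylates tert-butyl vinyl ether 13 (pyridine, CH2Cl2, 0 °C → rt), which comes back to the route at 15.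

**Further compounds**
F1 | step 7 | ring B ester (ring B as in 15) of (3S,4S)-4-tert-butoxy-3-(TBSO)-2-methoxy-2-methyl-3,4-dihydro-2H-pyran-6-carboxylic acid, mixture of anomers | CC(C)(C)OC(=O)[C@@]1(OC(=O)C2=C[C@H](OC(C)(C)C)[C@H](O[Si](C)(C)C(C)(C)C)C(C)(OC)O2)C[C@H](OCc2ccccc2)[C@H](O[Si](C)(C)C(C)(C)C)[C@@H](O[Si](C)(C)C(C)(C)C)C1
F2 | step 3 | tert-butyl (3S,4S)-4-(benzyloxy)-3-(TBSO)-2-methoxy-2-methyl-3,4-dihydro-2H-pyran-6-carboxylate, mixture of anomers | CC(C)(C)OC(=O)C1=C[C@H](OCc2ccccc2)[C@H](O[Si](C)(C)C(C)(C)C)C(C)(OC)O1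
F3 | step 6 | tert-butyl (1R,3S,4S,5S)-3-(benzyloxy)-4,5-bis(TBSO)-1-[(chlorooxoacetyl)oxy]cyclohexane-1-carboxylate | CC(C)(C)OC(=O)[C@@]1(OC(=O)C(=O)Cl)C[C@H](OCc2ccccc2)[C@H](O[Si](C)(C)C(C)(C)C)[C@@H](O[Si](C)(C)C(C)(C)C)C1
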